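**Plan**

- Retrosynthesis: the target is C2-symmetric (axis through O1 of the oxolane ring and the midpoint of C3–C4). Both aryl–C(carbinol) bonds are cut in one operation, leaving two carbamate-activated exocyclic OCH2 arms on a trans-oxolane, and the ring bonds C2–C3 and C4–C5 are then cut to a succinate and a ClCH2OCH2Cl unit.
- Forward: the oxolane ring is made first by dialkylative closure of a chiral succinate dienolate, followed by ester reduction and carbamoylation. A two-directional lithiation–borylation–oxidation then joins both guaiacyl rings, and debenzylation ends the route.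
- Enabling feature: each carbinol carbon is an exocyclic oxygen-bearing carbon on ring C3/C4. As OCH2–OC(O)N(iPr)2 it is deprotonated to a configurationally stable α-oxy carbanion (polarity reversal of the usual aldehyde carbon). This carbon is joined to the nucleophilic aryl carbon of an arylboronic ester by a 1,2-shift from boron, the carbamate oxygen leaving and the C–B bond becoming the C–OH bond.
- Stereochemistry: C3/C4 (trans, R,R) come from the (−)-menthyl auxiliary in step 1. Both carbinol centres (S) come from (+)-sparteine in step 4 (retention at borylation, inversion at migration, retention at oxidation).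

Key step: step 4

Assumption: di-(−)-menthyl succinate, bis(chloromethyl) ether (a volatile carcinogen, handled in a closed system), (+)-sparteine and 2-[4-(benzyloxy)-3-methoxyphenyl]-4,4,5,5-tetramethyl-1,3,2-dioxaborolane are taken as catalogue compounds; the last is otherwise one Miyaura borylation away from 1-(benzyloxy)-4-bromo-2-methoxybenzene.

**Step 1**
Reactants: 1 di-(−)-menthyl succinate [bis((1R,2S,5R)-2-isopropyl-5-methylcyclohexyl) butanedioate]; 2 bis(chloromethyl) ether
Product: 5 di-(−)-menthyl (3R,4R)-tetrahydrofuran-3,4-dicarboxylate, via dilithium dienolate 3 (not isolated), via chloromethoxymethyl lithium enolate 4 (not isolated)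
Conditions: lithium 2,2,6,6-tetramethylpiperidide (2.2 equiv, from n-BuLi and 2,2,6,6-tetramethylpiperidine), THF, −78 °C; then 2 (1.05 equiv, slow addition), −78 → 0 °C
Reagents that add atoms: none
Why: Dialkylative ring closure (double enolate C-alkylation) of the lithium-bridged dienolate 3 with a 1,3-dielectrophile should proceed as with 1,ω-dihaloalkanes: the first alkylation occurs on the enolate face left open by the menthyl groups to give 4, whose pendant α-chloro ether is attacked 5-exo-tet by the second enolate carbon anti to the first ester, so that the auxiliary sets both new stereocentres as trans-(3R,4R).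

**Step 2**
Reactants: 5 di-(−)-menthyl (3R,4R)-tetrahydrofuran-3,4-dicarboxylate
Product: 6 [(3S,4S)-tetrahydrofuran-3,4-diyl]dimethanol
Conditions: LiAlH4, THF, 0 °C → reflux; aqueous NaOH work-up; menthol removed by hexane/water partition
Reagents that add atoms: none
Why: Ester reduction with LiAlH4 converts both menthyl esters into primary alcohols without touching C3 or C4 (the descriptors become S only through the changed CIP ranking) and returns the auxiliary as menthol.

**Step 3**
Reactants: 6 [(3S,4S)-tetrahydrofuran-3,4-diyl]dimethanol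
Product: 7 [(3R,4R)-tetrahydrofuran-3,4-diyl]bis(methylene) bis(N,N-diisopropylcarbamate)
Conditions: iPr2NCOCl (2.5 equiv), Et3N, 4-(dimethylamino)pyridine (cat.), CH2Cl2, reflux
Reagents that add atoms: N,N-diisopropylcarbamoyl chloride, CC(C)N(C(C)C)C(Cl)=O
Why: O-Carbamoylation of the two primary alcohols installs the N,N-diisopropylcarbamoyl groups that direct the α-lithiation and later act as leaving groups, and no stereocentre is affected (the descriptors return to R by CIP ranking only).

**Step 4**
Reactants: 7 [(3R,4R)-tetrahydrofuran-3,4-diyl]bis(methylene) bis(N,N-diisopropylcarbamate); 8 2-[4-(benzyloxy)-3-methoxyphenyl]-4,4,5,5-tetramethyl-1,3,2-dioxaborolane (two molecules react per molecule of 7)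
Product: 12 (S,S)-[(3R,4R)-tetrahydrofuran-3,4-diyl]bis{[4-(benzyloxy)-3-methoxyphenyl]methanol}, via dilithiated bis-carbamate 9 (not isolated), via bis(boronate) complex 10 (not isolated), via bis(pinacol boronic ester) 11 (not isolated)
Conditions: s-BuLi (2.8 equiv), (+)-sparteine (2.8 equiv), Et2O, −78 °C, 5 h; 8 (3 equiv), −78 °C, 1 h; MgBr2·OEt2, −78 → 35 °C; then 2 M NaOH, 30% H2O2, THF, 0 °C → rt
Reagents that add atoms: hydrogen peroxide, OO
Why: Carbamate-directed deprotonation by s-BuLi/(+)-sparteine removes the pro-R hydrogen of each exocyclic OCH2 group to give the dipole-stabilised, configurationally stable α-oxy organolithium 9, which attacks boron of 8 with retention to form bis(boronate) 10; on warming with MgBr2 the aryl carbon shifts from boron to carbon anti to the departing carbamate oxygen (inversion) to give 11, and alkaline H2O2 replaces boron by hydroxyl with retention. The closest known reaction type is the lithiation–borylation of primary O-alkyl N,N-diisopropylcarbamates with aryl pinacol boronic esters (a Matteson-type 1,2-metallate rearrangement), run here in both directions on one C2-symmetric bis-carbamate. The two carbons joined are both nucleophilic in their stable forms (α-oxy carbanion and aryl–boron carbon), the union being possible because the carbenoid carbon first donates to boron and then accepts the aryl group as the carbamate leaves. No ring is closed and the oxolane is a spectator. Both carbinol centres are set by the diamine (reagent control) and the sequence retention–inversion–retention should turn the (+)-sparteine-derived organolithium into the (S)-alcohol at each arm, the C2 axis ensuring that both arms meet the same relation to C3 and C4. The step needs lithiation at the carbamate CH2 and not at the ring OCH2 carbons C2 and C5 (secured by precomplexation of the base to the carbamoyl oxygen), migration of aryl and not of a pinacol oxygen (secured by the antiperiplanar aryl–B/C–O arrangement), and no ring closure between the two arms (secured by their trans placement on the ring).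

**Step 5**
Reactants: 12 (S,S)-[(3R,4R)-tetrahydrofuran-3,4-diyl]bis{[4-(benzyloxy)-3-methoxyphenyl]methanol}
Product: 13 (S,S)-[(3R,4R)-tetrahydrofuran-3,4-diyl]bis[(4-hydroxy-3-methoxyphenyl)methanol] (target)
Conditions: H2 (1 atm), 10% Pd/C, EtOAc, rt, stopped after uptake of two equivalents
Reagents that add atoms: none
Why: Hydrogenolysis of the two aryl benzyl ethers over Pd/C under neutral conditions should free the phenols faster than it attacks the secondary benzylic alcohols, and the four stereocentres are not involved.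

**Compound list**

1 | di-(−)-menthyl succinate [bis((1R,2S,5R)-2-isopropyl-5-methylcyclohexyl) butanedioate] | O=C(CCC(=O)O[C@@H]1C[C@H](C)CC[C@H]1C(C)C)O[C@@H]2C[C@H](C)CC[C@H]2C(C)C | starting material
2 | bis(chloromethyl) ether | ClCOCCl | starting material
3 | dilithium dienolate of 1 [dilithium 1,4-bis(menthyloxy)buta-1,3-diene-1,4-diolate] | [Li]OC(=CC=C(O[Li])O[C@@H]1C[C@H](C)CC[C@H]1C(C)C)O[C@@H]2C[C@H](C)CC[C@H]2C(C)C | intermediate
4 | lithium enolate of di-(−)-menthyl (R)-2-[(chloromethoxy)methyl]succinate | ClCOC[C@H](C(=O)O[C@@H]1C[C@H](C)CC[C@H]1C(C)C)C=C(O[Li])O[C@@H]2C[C@H](C)CC[C@H]2C(C)C | intermediate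
5 | di-(−)-menthyl (3R,4R)-tetrahydrofuran-3,4-dicarboxylate | O=C(O[C@@H]1C[C@H](C)CC[C@H]1C(C)C)[C@H]2COC[C@@H]2C(=O)O[C@@H]3C[C@H](C)CC[C@H]3C(C)C | intermediate
6 | [(3S,4S)-tetrahydrofuran-3,4-diyl]dimethanol | OC[C@H]1COC[C@@H]1CO | intermediate
7 | [(3R,4R)-tetrahydrofuran-3,4-diyl]bis(methylene) bis(N,N-diisopropylcarbamate) | CC(C)N(C(C)C)C(=O)OC[C@H]1COC[C@@H]1COC(=O)N(C(C)C)C(C)C | intermediate
8 | 2-[4-(benzyloxy)-3-methoxyphenyl]-4,4,5,5-tetramethyl-1,3,2-dioxaborolane | COc1cc(B2OC(C)(C)C(C)(C)O2)ccc1OCc1ccccc1 | starting material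
9 | (R,R)-α,α'-dilithio derivative of 7 (present as its bis[(+)-sparteine] complex) | CC(C)N(C(C)C)C(=O)O[C@H]([Li])[C@H]1COC[C@@H]1[C@@H]([Li])OC(=O)N(C(C)C)C(C)C | intermediate
10 | dilithium bis(boronate) complex from 9 and two molecules of 8 (boron on each (R)-carbamoyloxy carbon) | CC(C)N(C(C)C)C(=O)O[C@H]([B-]3(c4ccc(OCc5ccccc5)c(OC)c4)OC(C)(C)C(C)(C)O3)[C@H]2COC[C@@H]2[C@@H]([B-]3(c4ccc(OCc5ccccc5)c(OC)c4)OC(C)(C)C(C)(C)O3)OC(=O)N(C(C)C)C(C)C.[Li+].[Li+] | intermediate
11 | 2,2'-{(3R,4R)-tetrahydrofuran-3,4-diylbis[(S)-(4-(benzyloxy)-3-methoxyphenyl)methylene]}bis(4,4,5,5-tetramethyl-1,3,2-dioxaborolane) | COc1cc([C@@H](B3OC(C)(C)C(C)(C)O3)[C@H]2COC[C@@H]2[C@H](B3OC(C)(C)C(C)(C)O3)c2ccc(OCc3ccccc3)c(OC)c2)ccc1OCc1ccccc1 | intermediate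
12 | (S,S)-[(3R,4R)-tetrahydrofuran-3,4-diyl]bis{[4-(benzyloxy)-3-methoxyphenyl]methanol} | COc1cc([C@@H](O)[C@H]2COC[C@@H]2[C@H](O)c2ccc(OCc3ccccc3)c(OC)c2)ccc1OCc1ccccc1 | intermediate
13 | (S,S)-[(3R,4R)-tetrahydrofuran-3,4-diyl]bis[(4-hydroxy-3-methoxyphenyl)methanol] | COc1cc([C@@H](O)[C@H]2COC[C@@H]2[C@H](O)c2ccc(O)c(OC)c2)ccc1O | target

**Step count and risks**

Total step count: 5. Longest linear sequence: 5 (steps 1 to 5 from compound 1).

Steps most likely to fail:

1. Step 4. The double deprotonation may stop at one arm, the existing C3/C4 centres may erode the reagent control (mismatched pairing), or the 1,2-migration may be slow. Fallback, setting out from 6 and coming back at 12: Swern oxidation ((COCl)2, DMSO, Et3N, CH2Cl2, −78 °C) should give (3R,4R)-tetrahydrofuran-3,4-dicarbaldehyde F1, used cold and crude to limit epimerisation. Addition of [4-(benzyloxy)-3-methoxyphenyl]magnesium bromide F2 (from 1-(benzyloxy)-4-bromo-2-methoxybenzene and Mg in THF) forms the same aryl–carbon bonds and should give [(3R,4R)-tetrahydrofuran-3,4-diyl]bis{[4-(benzyloxy)-3-methoxyphenyl]methanol} as a mixture of carbinol epimers F3. Dess–Martin oxidation should give the diketone [(3R,4R)-tetrahydrofuran-3,4-diyl]bis{[4-(benzyloxy)-3-methoxyphenyl]methanone} F4. Corey–Bakshi–Shibata reduction with (R)-1-methyl-3,3-diphenyltetrahydro-1H,3H-pyrrolo[1,2-c][1,3,2]oxazaborole and BH3·SMe2 (aryl as the large group) should set both (S)-carbinols and return 12.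

2. Step 1. The bifunctional α-chloro ether may alkylate on oxygen or oligomerise the dienolate, and the facial selectivity may be lower than with dihaloalkanes. Fallback, setting out from 2 and coming back at 6: reductive 1,3-elimination of 2 (Mn powder, PbCl2 cat., NaI, THF) should generate the parent carbonyl ylide, whose stereospecific (3+2) cycloaddition to dimethyl fumarate should give racemic dimethyl trans-tetrahydrofuran-3,4-dicarboxylate F5. Saponification (LiOH, THF–H2O) should give racemic trans-tetrahydrofuran-3,4-dicarboxylic acid F6. Classical resolution by crystallisation of the salt with an enantiopure 1-phenylethylamine and liberation with acid should give (3R,4R)-tetrahydrofuran-3,4-dicarboxylic acid F7 (configuration to be confirmed by correlation with 6). Reduction with BH3·THF returns 6.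

3. Step 5. Once the phenols are free, the electron-rich benzylic C–O bonds may be hydrogenolysed (over-reduction). Fallback, setting out from 7 and coming back at 13: commercial 2-methoxy-4-(4,4,5,5-tetramethyl-1,3,2-dioxaborolan-2-yl)phenol is silylated (iPr3SiCl, imidazole, DMF) to triisopropyl[2-methoxy-4-(4,4,5,5-tetramethyl-1,3,2-dioxaborolan-2-yl)phenoxy]silane F8. F8 replaces 8 in the lithiation–borylation of 7 (conditions of step 4 up to the migration), which should run through 9, the corresponding dilithium bis(boronate) complex F9 and the bis(pinacol boronic ester) F10. Oxidation with NaBO3·4H2O in THF–H2O should give (S,S)-[(3R,4R)-tetrahydrofuran-3,4-diyl]bis{[3-methoxy-4-(triisopropylsilyloxy)phenyl]methanol} F11. Bu4NF buffered with AcOH in THF at 0 °C then removes the silyl groups without any reductive step and gives 13.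

**Further compounds**

F1 | step 4 | (3R,4R)-tetrahydrofuran-3,4-dicarbaldehyde | O=C[C@H]1COC[C@@H]1C=O
F2 | step 4 | [4-(benzyloxy)-3-methoxyphenyl]magnesium bromide | COc1cc([Mg]Br)ccc1OCc1ccccc1
F3 | step 4 | [(3R,4R)-tetrahydrofuran-3,4-diyl]bis{[4-(benzyloxy)-3-methoxyphenyl]methanol}, mixture of carbinol epimers | COc1cc(C(O)[C@H]2COC[C@@H]2C(O)c2ccc(OCc3ccccc3)c(OC)c2)ccc1OCc1ccccc1
F4 | step 4 | [(3R,4R)-tetrahydrofuran-3,4-diyl]bis{[4-(benzyloxy)-3-methoxyphenyl]methanone} | COc1cc(C(=O)[C@H]2COC[C@@H]2C(=O)c2ccc(OCc3ccccc3)c(OC)c2)ccc1OCc1ccccc1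
F5 | step 1 | racemic dimethyl trans-tetrahydrofuran-3,4-dicarboxylate | COC(=O)[C@H]1COC[C@@H]1C(=O)OC.COC(=O)[C@@H]1COC[C@H]1C(=O)OC
F6 | step 1 | racemic trans-tetrahydrofuran-3,4-dicarboxylic acid | OC(=O)[C@H]1COC[C@@H]1C(=O)O.OC(=O)[C@@H]1COC[C@H]1C(=O)O
F7 | step 1 | (3R,4R)-tetrahydrofuran-3,4-dicarboxylic acid | OC(=O)[C@H]1COC[C@@H]1C(=O)O
F8 | step 5 | triisopropyl[2-methoxy-4-(4,4,5,5-tetramethyl-1,3,2-dioxaborolan-2-yl)phenoxy]silane | COc1cc(B2OC(C)(C)C(C)(C)O2)ccc1O[Si](C(C)C)(C(C)C)C(C)C
F9 | step 5 | dilithium bis(boronate) complex from 9 and two molecules of F8 | CC(C)N(C(C)C)C(=O)O[C@H]([B-]3(c4ccc(O[Si](C(C)C)(C(C)C)C(C)C)c(OC)c4)OC(C)(C)C(C)(C)O3)[C@H]2COC[C@@H]2[C@@H]([B-]3(c4ccc(O[Si](C(C)C)(C(C)C)C(C)C)c(OC)c4)OC(C)(C)C(C)(C)O3)OC(=O)N(C(C)C)C(C)C.[Li+].[Li+]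
F10 | step 5 | 2,2'-{(3R,4R)-tetrahydrofuran-3,4-diylbis[(S)-(3-methoxy-4-(triisopropylsilyloxy)phenyl)methylene]}bis(4,4,5,5-tetramethyl-1,3,2-dioxaborolane) | COc1cc([C@@H](B3OC(C)(C)C(C)(C)O3)[C@H]2COC[C@@H]2[C@H](B3OC(C)(C)C(C)(C)O3)c2ccc(O[Si](C(C)C)(C(C)C)C(C)C)c(OC)c2)ccc1O[Si](C(C)C)(C(C)C)C(C)C
F11 | step 5 | (S,S)-[(3R,4R)-tetrahydrofuran-3,4-diyl]bis{[3-methoxy-4-(triisopropylsilyloxy)phenyl]methanol} | COc1cc([C@@H](O)[C@H]2COC[C@@H]2[C@H](O)c2ccc(O[Si](C(C)C)(C(C)C)C(C)C)c(OC)c2)ccc1O[Si](C(C)C)(C(C)C)C(C)C
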